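- By 4.00 min the beta run reads 22.3% monomer in chains and the zeta run 52.2%, both from [free monomer] = 0.20 M; I want the average chain length in south-west and west.

| flask | free monomer | initiator | remark | time |
|---|---|---|---|---|
| beta | 0.20 M | 1.2 mol% | run made earlier |  |
| zeta | 0.20 M | 3.8 mol% | run made earlier |  |
| south-west | 0.20 M | 5.8 mol% |  | 5.0 min |
| west | 0.20 M | 1.5 mol% |  | 5.0 min |

- beta (time / min: monomer in chains / %): 0.667: 3.8; 1.33: 9.0; 2.00: 13.8; 2.50: 17.3; 3.00: 21.4; 4.00: 22.3
- zeta (time / min: monomer in chains / %): 0.667: 15.3; 1.33: 27.0; 2.00: 34.9; 2.50: 39.3; 3.00: 44.0; 4.00: 52.2

(readings scatter by 1 percentage point)

1. which of the two ends with the longer chains by the average number of monomer units in a chain (chains begun, living or dead) ("neither" if they lie within 10%) (south-west / west / neither)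
2. average number of monomer units in a chain (chains begun, living or dead) at the end, south-west
3. average number of monomer units in a chain (chains begun, living or dead) at the end, west

- the average divides the monomer in chains by the number of chains begun, living and dead together
- the earlier runs do not show the number of chains; that part of a forecast is a guess

- My zero is the statistical case: each initiator begins one chain and the whole charge of free monomer divides equally, so the even-share length is one over the loading, 17.2 in south-west and 66.7 in west.
- Here is the oddity: beta's even-share length of 83.3 is 3.17 times zeta's 26.3, yet on that same count of chains their lengths read 18.6 and 13.7, a ratio of 1.35.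
- It clears up once I write length as even-share length times the fraction in chains: zeta's fraction is larger than beta's, so the extra initiator shortens the scale and fills more of it.
- South-west has to fill 3.87 times west's fraction to draw level. West has more initiator than beta and more time, so I use beta's reading as its floor. That asks 86.2% of south-west; zeta, with less initiator and less time, reads 52.2% and gains 8.2 percentage points over its last interval of 1.00 min. South-west may well pass zeta, but I judge 86.2% out of reach, and I commit to west.
- The forecast gives 13.6 for south-west and 19 for west, hence west, and warns: “This assumes every initiator molecule starts one chain, which the runs cannot show.”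
- The flasks give 11.1 and 22.9, so west is longer; the forecast stands higher for south-west and lower for west.

    free monomer + initiator → living end + monomer in chains (k = 0.570 M⁻¹ s⁻¹)
    free monomer + living end → monomer in chains + living end, rate k2*[living end]*[free monomer] (k = 0.770 M⁻¹ s⁻¹)
    monomer in chains + living end → free monomer + living end, rate k3*[living end] as long as [monomer in chains] is above zero (k = 0.0460 s⁻¹)
    2 free monomer → homo dimer (k = 3.10 × 10⁻⁴ M⁻¹ s⁻¹)

- Even-share length times monomer in chains gives 11.1 for south-west at 64.4% and 22.9 for west at 34.4%, with initiator at 0% in west; the neighbour of west with 3.8 mol% initiator has 26.3 times 57.1%, or 15.0. In west at 5.00 min, monomer in chains is made 2.12 times faster than it is used up, each step taken net, down from 2.67 at 2.31 min, and by 50.0 min it stands at 64.0%, a length of 42.6.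

(The runs are calculated on assumed constants; noise was put on by code.)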